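**Plan**

- Retrosynthetic cuts: (a) the exocyclic C5=CH bond, made by vinylogous aldol condensation of a 3-aryltetronic acid with an aryl aldehyde; (b) the C3–C4 and acyl–O bonds of the tetronic acid, made by transesterification and Dieckmann closure; (c) the aryl–CH2 and aryl–prenyl bonds, both grown from the two C–Br bonds of 2,5-dibromohydroquinone.
- Enabling feature: in the dihydrobenzofuran, the ring oxygen O1 (on C2) and the tertiary hydroxyl (on the exocyclic CMe2 carbon) are vicinal. Ring O1–C2–C3–C3a–C7a is therefore the 1,2-oxygen-shift isomer of ring O1–C2(Me2)–C3(OH)–C4–C4a–C8a of a 2,2-dimethylchroman-3-ol, and it is made by contraction of that six-membered ring.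
- Forward order: chromene, epoxide, chromanol, ring contraction (five-membered ring, tertiary carbinol and stereocentre in one operation), aldehyde; separately dibromohydroquinone, arylacetate, tetronic acid; then union at the exocyclic alkene and removal of the acetals.
- Stereochemistry: C3 of the chroman is set (S) by catalytic asymmetric epoxidation, is untouched by the hydrogenolysis, and is inverted stereospecifically to (R) at C2 of the dihydrobenzofuran. The Z alkene arises under thermodynamic control.

Key step: step 3

Assumption: the (S,S) enantiomer of the epoxidation catalyst is taken to give the (3S,4S)-epoxide (the mirror-image catalyst is used if the sense proves opposite); tetronic acids are drawn as the 4-hydroxyfuran-2(5H)-one tautomer, as in the target.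

**Route**

Step 1
Reactants: 1 2,2-dimethyl-2H-chromene-6-carbonitrile
Product: 2 (3S,4S)-3,4-epoxy-2,2-dimethylchromane-6-carbonitrile
Conditions: aq. NaOCl (Na2HPO4 buffer, pH 11.3), chloro[(S,S)-N,N'-bis(3,5-di-tert-butylsalicylidene)cyclohexane-1,2-diaminato]manganese (3 mol%), 4-phenylpyridine N-oxide (10 mol%), CH2Cl2, 0 °C
Reagents that add atoms: sodium hypochlorite, [Na+].[O-]Cl
Why: Jacobsen–Katsuki epoxidation, for which cis-configured cyclic 2,2-dimethylchromenes are the best substrate class; the chiral manganese-oxo species delivers oxygen to one face of the C3=C4 bond and should set C3 as (S) with high enantioselectivity.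

Step 2
Reactants: 2 (3S,4S)-3,4-epoxy-2,2-dimethylchromane-6-carbonitrile
Product: 3 (3S)-3-hydroxy-2,2-dimethylchromane-6-carbonitrile
Conditions: H2 (1 atm), 10% Pd/C, EtOAc, rt
Reagents that add atoms: none
Why: Hydrogenolysis of a benzylic epoxide on palladium cleaves only the benzylic C4–O bond, so the C3–O bond and its (S) configuration are untouched, and an aryl nitrile should survive neutral conditions at 1 atm.

Step 3
Reactants: 3 (3S)-3-hydroxy-2,2-dimethylchromane-6-carbonitrile
Product: 6 (2R)-2-(2-hydroxypropan-2-yl)-2,3-dihydro-1-benzofuran-5-carbonitrile, via chromanyl triflate 4 (not isolated), via bridged oxiranium triflate 5 (not isolated)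
Conditions: Tf2O, 2,6-lutidine, CH2Cl2, −78 → −20 °C; then MeCN/H2O, NaHCO3, −20 → 40 °C
Reagents that add atoms: water, O
Why: O-Triflation gives 4, whose half-chair with pseudo-equatorial OTf holds the ring oxygen O1 antiperiplanar to the C3–OTf bond, so O1 displaces triflate from the rear to form the bridged oxiranium ion 5, and water then opens 5 at the tertiary carbon C2 (the longer, more cationic O1–C2 bond), which leaves O1 on C3, turns the six-membered ring into the five-membered one and creates the tertiary carbinol. The closest known reaction type is the ring contraction of 3-sulfonyloxytetrahydropyrans, pyranoside 2-triflates and activated 2,2-dimethylchroman-3-ols through ring-oxygen participation (1,2-oxygen shift via an oxiranium ion), the reverse of the hydroxyalkyl-tetrahydrofuran to tetrahydropyranol expansion. The only ring closed is the dihydrofuran, by intramolecular SN2 attack of O1 on C3, 5-exo-tet with respect to that ring (3-exo-tet for the transient oxirane). The single stereocentre is controlled by the substrate: C3 undergoes exactly one backside substitution and the opening occurs at the achiral C2, so (S)-3 should give (R)-6 with clean inversion. The step needs oxygen participation to beat aryl participation, methyl shift and β-elimination, and needs water to attack C2 and not C3; the antiperiplanar O1, the cyano-deactivated arene, the buffered non-nucleophilic medium and the gem-dimethyl substitution at C2 secure this.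

Step 4
Reactants: 6 (2R)-2-(2-hydroxypropan-2-yl)-2,3-dihydro-1-benzofuran-5-carbonitrile
Product: 8 (2R)-2-(2-hydroxypropan-2-yl)-2,3-dihydro-1-benzofuran-5-carbaldehyde, via aluminium aldimine 7 (not isolated)
Conditions: i-Bu2AlH (2.5 equiv), CH2Cl2, −78 → −40 °C; then 1 M aq. HCl, 0 °C, short contact
Reagents that add atoms: water, O
Why: Partial reduction of a nitrile by i-Bu2AlH stops at the N-aluminio aldimine, which hydrolyses to the aldehyde on work-up; one further equivalent is consumed by the tertiary hydroxyl as its aluminium alkoxide, and the stereocentre is not involved.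

Step 5
Reactants: 9 2,5-dibromobenzene-1,4-diol
Product: 10 1,4-dibromo-2,5-bis(methoxymethoxy)benzene
Conditions: NaH, DMF, 0 °C; MOMCl, 0 °C → rt
Reagents that add atoms: chloromethyl methyl ether (MOMCl), COCCl
Why: Williamson-type O-alkylation of the bis-phenoxide gives acetals that tolerate the organolithium, zinc enolate and alkoxide steps that follow.

Step 6
Reactants: 10 1,4-dibromo-2,5-bis(methoxymethoxy)benzene; 11 prenyl bromide (1-bromo-3-methylbut-2-ene)
Product: 13 1-bromo-2,5-bis(methoxymethoxy)-4-(3-methylbut-2-en-1-yl)benzene, via aryllithium 12 (not isolated)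
Conditions: n-BuLi (1.05 equiv), THF, −78 °C; CuBr·SMe2 (10 mol%), 11, −78 → 0 °C
Reagents that add atoms: none
Why: Bromine–lithium exchange on the symmetric dibromide stops after one exchange because a second would build a dianion, and copper-catalysed SN2 allylation of the aryllithium with prenyl bromide gives the linear prenyl arene.

Step 7
Reactants: 13 1-bromo-2,5-bis(methoxymethoxy)-4-(3-methylbut-2-en-1-yl)benzene; 14 (2-ethoxy-2-oxoethyl)zinc bromide (BrZnCH2CO2Et, solution in THF)
Product: 15 ethyl 2-[2,5-bis(methoxymethoxy)-4-(3-methylbut-2-en-1-yl)phenyl]acetate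
Conditions: Pd2(dba)3 (2 mol%), XPhos (8 mol%), THF, 65 °C
Reagents that add atoms: none
Why: Palladium-catalysed α-arylation of an ester with its Reformatsky reagent (Negishi-type coupling) runs under near-neutral conditions that spare the acetals and the prenyl alkene, and the bulky biarylphosphine allows oxidative addition into the electron-rich ortho-alkoxy aryl bromide.

Step 8
Reactants: 15 ethyl 2-[2,5-bis(methoxymethoxy)-4-(3-methylbut-2-en-1-yl)phenyl]acetate; 16 methyl glycolate
Product: 18 3-[2,5-bis(methoxymethoxy)-4-(3-methylbut-2-en-1-yl)phenyl]-4-hydroxyfuran-2(5H)-one, via glycolate diester 17 (not isolated)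
Conditions: t-BuOK (2.5 equiv), DMF, rt; then cold 1 M aq. HCl to pH 3
Reagents that add atoms: none
Why: Tandem transesterification and Dieckmann condensation, a known one-pot entry to 3-aryltetronic acids from alkyl arylacetates and methyl glycolate, is driven by formation of the stable tetronate anion.

Step 9
Reactants: 18 3-[2,5-bis(methoxymethoxy)-4-(3-methylbut-2-en-1-yl)phenyl]-4-hydroxyfuran-2(5H)-one; 8 (2R)-2-(2-hydroxypropan-2-yl)-2,3-dihydro-1-benzofuran-5-carbaldehyde
Product: 19 (5Z)-3-[2,5-bis(methoxymethoxy)-4-(3-methylbut-2-en-1-yl)phenyl]-4-hydroxy-5-{[(2R)-2-(2-hydroxypropan-2-yl)-2,3-dihydro-1-benzofuran-5-yl]methylidene}furan-2(5H)-one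
Conditions: DBU (3 equiv), MeCN, 60 °C, argon; then cold dilute aq. HCl to pH 3
Reagents that add atoms: none
Why: Vinylogous aldol (Knoevenagel-type) condensation of a 3-substituted tetronic acid at C5 with an aromatic aldehyde, followed by loss of water, is known to give pulvinones; the Z alkene (aryl syn to the ring oxygen, away from the C4 hydroxyl) is the thermodynamic isomer, and the free tertiary hydroxyl and the stereocentre are inert to the amidine base.

Step 10
Reactants: 19 (5Z)-3-[2,5-bis(methoxymethoxy)-4-(3-methylbut-2-en-1-yl)phenyl]-4-hydroxy-5-{[(2R)-2-(2-hydroxypropan-2-yl)-2,3-dihydro-1-benzofuran-5-yl]methylidene}furan-2(5H)-one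
Product: 20 (5Z)-3-[2,5-dihydroxy-4-(3-methylbut-2-en-1-yl)phenyl]-4-hydroxy-5-{[(2R)-2-(2-hydroxypropan-2-yl)-2,3-dihydro-1-benzofuran-5-yl]methylidene}furan-2(5H)-one (CNP0601419.1)
Conditions: 3 M aq. HCl, THF, 40 °C, monitored and stopped at full conversion
Reagents that add atoms: none
Why: Acid hydrolysis of aryl methoxymethyl acetals is routine for prenylated phenols under mild aqueous acid, and the Z alkene is the acid-stable isomer; a non-alcoholic medium is chosen to avoid O-alkyl exchange at the tetronic acid.

**Compound list**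

1 | 2,2-dimethyl-2H-chromene-6-carbonitrile | CC1(C)C=Cc2cc(C#N)ccc2O1 | starting material
2 | (3S,4S)-3,4-epoxy-2,2-dimethylchromane-6-carbonitrile | N#Cc1ccc2c(c1)[C@@H]1O[C@@H]1C(C)(C)O2 | intermediate
3 | (3S)-3-hydroxy-2,2-dimethylchromane-6-carbonitrile | N#Cc1ccc2c(c1)C[C@H](O)C(C)(C)O2 | intermediate
4 | (3S)-6-cyano-2,2-dimethylchroman-3-yl trifluoromethanesulfonate | N#Cc1ccc2c(c1)C[C@H](OS(=O)(=O)C(F)(F)F)C(C)(C)O2 | intermediate (not isolated)
5 | bridged aryl oxiranium triflate, in which the former chroman oxygen spans C2 and C3 and the ring-fusion CH has the configuration of 6 | N#Cc1ccc2c(c1)C[C@H]1[O+]2C1(C)C.[O-]S(=O)(=O)C(F)(F)F | intermediate (not isolated)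
6 | (2R)-2-(2-hydroxypropan-2-yl)-2,3-dihydro-1-benzofuran-5-carbonitrile | N#Cc1ccc2c(c1)C[C@H](C(C)(C)O)O2 | intermediate
7 | N-(diisobutylaluminio) aldimine of 8, with the tertiary oxygen as its diisobutylaluminium alkoxide | CC(C)C[Al](CC(C)C)N=Cc1ccc2c(c1)C[C@H](C(C)(C)O[Al](CC(C)C)CC(C)C)O2 | intermediate (not isolated)
8 | (2R)-2-(2-hydroxypropan-2-yl)-2,3-dihydro-1-benzofuran-5-carbaldehyde | O=Cc1ccc2c(c1)C[C@H](C(C)(C)O)O2 | intermediate
9 | 2,5-dibromobenzene-1,4-diol | Oc1cc(Br)c(O)cc1Br | starting material
10 | 1,4-dibromo-2,5-bis(methoxymethoxy)benzene | COCOc1cc(Br)c(OCOC)cc1Br | intermediate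
11 | prenyl bromide (1-bromo-3-methylbut-2-ene) | CC(C)=CCBr | starting material
12 | [4-bromo-2,5-bis(methoxymethoxy)phenyl]lithium | COCOc1cc(Br)c(OCOC)cc1[Li] | intermediate (not isolated)
13 | 1-bromo-2,5-bis(methoxymethoxy)-4-(3-methylbut-2-en-1-yl)benzene | COCOc1cc(Br)c(OCOC)cc1CC=C(C)C | intermediate
14 | (2-ethoxy-2-oxoethyl)zinc bromide | CCOC(=O)C[Zn]Br | starting material
15 | ethyl 2-[2,5-bis(methoxymethoxy)-4-(3-methylbut-2-en-1-yl)phenyl]acetate | CCOC(=O)Cc1cc(OCOC)c(CC=C(C)C)cc1OCOC | intermediate
16 | methyl glycolate (methyl 2-hydroxyacetate) | COC(=O)CO | starting material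
17 | 2-methoxy-2-oxoethyl 2-[2,5-bis(methoxymethoxy)-4-(3-methylbut-2-en-1-yl)phenyl]acetate | COC(=O)COC(=O)Cc1cc(OCOC)c(CC=C(C)C)cc1OCOC | intermediate (not isolated)
18 | 3-[2,5-bis(methoxymethoxy)-4-(3-methylbut-2-en-1-yl)phenyl]-4-hydroxyfuran-2(5H)-one | O=C1OCC(O)=C1c1cc(OCOC)c(CC=C(C)C)cc1OCOC | intermediate
19 | (5Z)-3-[2,5-bis(methoxymethoxy)-4-(3-methylbut-2-en-1-yl)phenyl]-4-hydroxy-5-{[(2R)-2-(2-hydroxypropan-2-yl)-2,3-dihydro-1-benzofuran-5-yl]methylidene}furan-2(5H)-one | CC(C)=CCc1cc(OCOC)c(C2=C(O)/C(=C/c3ccc4c(c3)C[C@H](C(C)(C)O)O4)OC2=O)cc1OCOC | intermediate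
20 | (5Z)-3-[2,5-dihydroxy-4-(3-methylbut-2-en-1-yl)phenyl]-4-hydroxy-5-{[(2R)-2-(2-hydroxypropan-2-yl)-2,3-dihydro-1-benzofuran-5-yl]methylidene}furan-2(5H)-one | CC(C)=CCc1cc(O)c(C2=C(O)/C(=C/c3ccc4c(c3)C[C@H](C(C)(C)O)O4)OC2=O)cc1O | target

**Count**

Total steps: 10. Longest linear sequence: 6 steps (steps 1–4, 9, 10; the branch through steps 5–8, 9, 10 is equally long).

**Steps most likely to fail**

Step 3. The oxiranium ion may partition away from water capture: proton loss from the gem-dimethyl group, β-elimination of the triflate, or return to the chromanol could compete, the more so because the cyano group weakens the participating ether oxygen. The fallback sets out from 3 and makes proton loss the planned outcome. Activation with Tf2O and 2,6-di-tert-butyl-4-methylpyridine in dry CH2Cl2 (−78 °C → rt), a known dehydrative ring contraction of 2,2-dimethylchroman-3-ols, should give (2R)-2-(prop-1-en-2-yl)-2,3-dihydro-1-benzofuran-5-carbonitrile F1 with the same inversion at the stereocentre. Mukaiyama hydration of the 1,1-disubstituted alkene (Co(acac)2, PhSiH3, O2, THF, rt, then reductive work-up) then installs the tertiary hydroxyl by hydrogen-atom transfer and oxygen trapping, without touching the stereocentre. The fallback comes back to the route at 6.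

Step 9. Attack of C5 on the electron-rich aldehyde may be slow, or the aldol stage may revert or dehydrate incompletely, leaving E/Z mixtures. The fallback sets out from 18 and 8 and replaces the one-pot condensation by a directed aldol and elimination on the 4-O-methyl tetronate. Compound 18 is O-methylated (Me2SO4, K2CO3, acetone) to 3-[2,5-bis(methoxymethoxy)-4-(3-methylbut-2-en-1-yl)phenyl]-4-methoxyfuran-2(5H)-one F2, and 8 is silylated (TMSCl, imidazole, DMF) to (2R)-2-[2-(trimethylsilyloxy)propan-2-yl]-2,3-dihydro-1-benzofuran-5-carbaldehyde F3. Deprotonation of F2 at C5 with LiN(i-Pr)2 in THF at −78 °C and addition of F3 should give the C5 aldol adduct F4 as a mixture of diastereomers at the two new centres. MsCl and Et3N convert it into the benzylic mesylate F5, which DBU eliminates by an E1cB path to the (5Z)-4-methoxy-5-arylidene furanone F6. Demethylation with LiBr in DMF at 80 °C, and cleavage of the silyl ether on aqueous citric acid work-up, return the route at 19.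

Step 10. Acid may ionise the tertiary carbinol (loss of water or ring expansion back towards the chromanol) or trigger addition of the freed ortho phenol to the prenyl alkene before both acetals are cleaved. The fallback sets out from 18 and moves the deprotection ahead of the union, so that the carbinol and the arylidene never meet acid. Hydrolysis of 18 (3 M aq. HCl, THF, rt, short contact) gives 3-[2,5-dihydroxy-4-(3-methylbut-2-en-1-yl)phenyl]-4-hydroxyfuran-2(5H)-one F7. Condensation of F7 with 8 under the conditions of step 9 (DBU, MeCN, 60 °C, strictly under argon to protect the hydroquinone) should deliver the target directly, so the fallback comes back at 20.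

**Further compounds**

F1 | step 3 | (2R)-2-(prop-1-en-2-yl)-2,3-dihydro-1-benzofuran-5-carbonitrile | N#Cc1ccc2c(c1)C[C@H](C(C)=C)O2
F2 | step 9 | 3-[2,5-bis(methoxymethoxy)-4-(3-methylbut-2-en-1-yl)phenyl]-4-methoxyfuran-2(5H)-one | COC1=C(c2cc(OCOC)c(CC=C(C)C)cc2OCOC)C(=O)OC1
F3 | step 9 | (2R)-2-[2-(trimethylsilyloxy)propan-2-yl]-2,3-dihydro-1-benzofuran-5-carbaldehyde | O=Cc1ccc2c(c1)C[C@H](C(C)(C)O[Si](C)(C)C)O2
F4 | step 9 | C5 aldol adduct of F2 and F3 (diastereomer mixture at C5 and the carbinol carbon) | COCOc1cc(C2=C(OC)C(C(O)c3ccc4c(c3)C[C@H](C(C)(C)O[Si](C)(C)C)O4)OC2=O)c(OCOC)cc1CC=C(C)C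
F5 | step 9 | methanesulfonate of aldol adduct F4 | COCOc1cc(C2=C(OC)C(C(OS(C)(=O)=O)c3ccc4c(c3)C[C@H](C(C)(C)O[Si](C)(C)C)O4)OC2=O)c(OCOC)cc1CC=C(C)C
F6 | step 9 | (5Z)-3-[2,5-bis(methoxymethoxy)-4-(3-methylbut-2-en-1-yl)phenyl]-4-methoxy-5-({(2R)-2-[2-(trimethylsilyloxy)propan-2-yl]-2,3-dihydro-1-benzofuran-5-yl}methylidene)furan-2(5H)-one | COCOc1cc(C2=C(OC)/C(=C/c3ccc4c(c3)C[C@H](C(C)(C)O[Si](C)(C)C)O4)OC2=O)c(OCOC)cc1CC=C(C)C
F7 | step 10 | 3-[2,5-dihydroxy-4-(3-methylbut-2-en-1-yl)phenyl]-4-hydroxyfuran-2(5H)-one | O=C1OCC(O)=C1c1cc(O)c(CC=C(C)C)cc1O
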